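**Retrosynthetic overview**
- The target is unmasked from a hepta-benzyl precursor; the two caffeates come from one double acylation of the C1/C5 diol, and the C1 carboxyl from a carboxyl-anion equivalent added to a C1 ketone.
- Key disconnection: the cyclohexanone is cut at C3–C4 and C5–C6 (formal [4+2]) into 3-(benzyloxy)cyclobutan-1-one (C6–C1–C2–C3, a latent 1,4-dipole opened by strain release) and a (Z)-2-silyloxyvinyl succinate (C4–C5, already carrying the O4 succinate).
- Enabling feature: C1 is a quaternary carbinol carbon flanked by the two ring methylenes C2 and C6 and lies 1,3 to the oxygenated C3, so the C6–C1–C2–C3(O) chain is a ring-opened 3-alkoxycyclobutanone. The vicinal C4–C5 diol is a glycolaldehyde enol whose O4 ester can act as a participating group.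
- Ring order: the carbocycle is the only ring made, and it is closed in the key step; all four ring stereocentres follow from that step (C3, C4, C5) and from the addition to the C1 ketone.

Key step: step 6

Remark: ring carbons keep the locants of the target acid throughout (C1 carboxyl carbon, C2/C6 methylenes, C3 free hydroxyl, C4 succinate, C5 caffeate), also where a systematic name numbers differently.

**Step 1**
Reactants: 1 4-(benzyloxy)-4-oxobutanoic acid (monobenzyl succinate)
Product: 2 benzyl prop-2-en-1-yl butanedioate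
Conditions: allyl bromide, K2CO3, DMF, rt
Reagents that add atoms: allyl bromide, C=CCBr
Why: SN2 O-alkylation of the carboxylate with an unhindered allylic bromide installs the allyl ester that serves as a latent 2-oxoethyl ester, and no stereocentre is formed.

**Step 2**
Reactants: 2 benzyl prop-2-en-1-yl butanedioate
Product: 4 benzyl 2-oxoethyl butanedioate, via ozonide 3 (not isolated)
Conditions: O3, CH2Cl2, −78 °C; then Me2S, −78 °C to rt
Reagents that add atoms: ozone, [O-][O+]=O
Why: Ozonolysis with reductive work-up cleaves the terminal alkene to the acyloxyacetaldehyde while both ester groups are inert to ozone.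

**Step 3**
Reactants: 4 benzyl 2-oxoethyl butanedioate
Product: 5 benzyl (Z)-2-[(triethylsilyl)oxy]ethenyl butanedioate
Conditions: TESOTf, Et3N, CH2Cl2, −78 to 0 °C
Reagents that add atoms: triethylsilyl trifluoromethanesulfonate, CC[Si](CC)(CC)OS(=O)(=O)C(F)(F)F
Why: Soft enolisation and O-silylation of the aldehyde (enol silane formation) should give the 2-acyloxy enol silane with the two oxygen substituents cis, the usual outcome for 2-acyloxy aldehydes, and the succinate methylenes are not acidic enough to compete.

**Step 4**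
Reactants: 6 3,4-bis(benzyloxy)benzaldehyde
Product: 7 (2E)-3-[3,4-bis(benzyloxy)phenyl]prop-2-enoic acid
Conditions: malonic acid, pyridine, piperidine (cat.), 90 °C
Reagents that add atoms: malonic acid, OC(=O)CC(=O)O
Why: Knoevenagel–Doebner condensation with in situ decarboxylation should give the thermodynamically favoured E-cinnamic acid.

**Step 5**
Reactants: 7 (2E)-3-[3,4-bis(benzyloxy)phenyl]prop-2-enoic acid
Product: 8 (2E)-3-[3,4-bis(benzyloxy)phenyl]prop-2-enoyl chloride
Conditions: (COCl)2, DMF (cat.), CH2Cl2, 0 °C to rt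
Reagents that add atoms: oxalyl chloride, ClC(=O)C(=O)Cl
Why: Acid chloride formation through the Vilsmeier-type chloroiminium intermediate leaves the benzyl ethers and the E-alkene untouched.

**Step 6**
Reactants: 9 3-(benzyloxy)cyclobutan-1-one; 5 benzyl (Z)-2-[(triethylsilyl)oxy]ethenyl butanedioate
Product: 12 benzyl (1R,2R,6R)-2-(benzyloxy)-4-oxo-6-[(triethylsilyl)oxy]cyclohexyl butanedioate (3-O-benzyl cis to the 4-succinate, 5-O-silyl trans to it), via oxocarbenium silyl enol ether 10 (not isolated), via dioxolanylium ion 11 (not isolated)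
Conditions: chiral BINOL-derived imidodiphosphorimidate (IDPi) Brønsted acid (3 mol %, silylated in situ by 5), 5 (1.3 equiv), toluene, −60 °C
Reagents that add atoms: none
Why: Proposed new method: the silylated chiral IDPi acid activates the ketone of 9, and the strained ring bond between the ketone α-carbon (C6) and the benzyloxy-bearing carbon (C3) ionises with push from the ether oxygen (donor–acceptor cyclobutanone, strain release) to the silyl enol ether/oxocarbenium ion pair 10, a 1,4-dipole. Enol silane 5 adds through its acyloxy-bearing carbon to the oxocarbenium carbon (forms C3–C4), and the resulting C5 silyloxocarbenium ion, bridged by the succinate carbonyl as dioxolanylium ion 11, is attacked by the tethered silyl enol ether carbon C6 (forms C5–C6 in a 6-(enolendo)-exo-trig Mukaiyama aldol closure of the only ring, through a chair), which releases the silylium catalyst. The closest known reactions are the racemic EtAlCl2- or SnCl4-mediated formal [4+2] cycloaddition of 3-alkoxycyclobutanones with silyl enol ethers and the IDPi-catalysed Mukaiyama aldol addition of aldehyde-derived enol silanes; new here are the chiral counter-anion control of the dipole and the 2-acyloxy enol silane as partner. The absolute sense at C3 is set by the confined chiral anion paired with the oxocarbenium ion, C4 is set relative to C3 by the topicity of this first C–C bond formation, for which the erythro (3,4-cis) mode is needed and is modelled on a synclinal open transition state with the hydrogen of the enol carbon over the C2 methylene (2-acyloxy enol silanes are known to add to TiCl4-activated aldehydes in the erythro sense), and C5 is set by anchimeric assistance of the O4 ester, which leaves only the face anti to O4 open, so that O5 ends trans to O4 as in a 1,2-trans glycosylation and equatorial, away from the axial 3-benzyloxy group. The step needs regioselectivity (secured by the polarisation of 5, silyloxy being a stronger donor than acyloxy), 4,5-trans selectivity (secured by the participating succinate) and 3,4-cis selectivity together with enantioselectivity (both resting on the catalyst, the least secured point). The electrophilic dipole and the electron-rich enediol partner are polarity-matched, which a Diels–Alder reaction of the corresponding 1-alkoxy-3-silyloxydiene with such a partner would not be.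

**Step 7**
Reactants: 12 benzyl (1R,2R,6R)-2-(benzyloxy)-4-oxo-6-[(triethylsilyl)oxy]cyclohexyl butanedioate
Product: 13 benzyl (1R,2R,4S,6R)-2-(benzyloxy)-4-hydroxy-4-[tris(methylsulfanyl)methyl]-6-[(triethylsilyl)oxy]cyclohexyl butanedioate
Conditions: HC(SMe)3, n-BuLi, THF, −78 °C; then 12, −78 °C; aq NH4Cl
Reagents that add atoms: tris(methylsulfanyl)methane, CSC(SC)SC
Why: 1,2-Addition of the bulky carboxyl-anion equivalent tris(methylsulfanyl)methyllithium to the ketone, which at −78 °C should outrun attack on the esters, is expected on the face opposite the axial 3-benzyloxy group (equatorial attack), so that the new C1 hydroxyl is cis to O3 and O4 and the carbon substituent is cis to O5.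

**Step 8**
Reactants: 13 benzyl (1R,2R,4S,6R)-2-(benzyloxy)-4-hydroxy-4-[tris(methylsulfanyl)methyl]-6-[(triethylsilyl)oxy]cyclohexyl butanedioate
Product: 14 benzyl (1S,3R,4R,5R)-3-(benzyloxy)-4-{[4-(benzyloxy)-4-oxobutanoyl]oxy}-1-hydroxy-5-[(triethylsilyl)oxy]cyclohexane-1-carboxylate
Conditions: HgCl2, HgO, BnOH, MeCN/H2O, rt
Reagents that add atoms: benzyl alcohol, OCc1ccccc1; water, O
Why: Thiophile-assisted solvolysis of the trithioorthoester (orthoester-to-ester unmasking) by benzyl alcohol and water should give the benzyl ester directly without touching the quaternary C1 stereocentre.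

**Step 9**
Reactants: 14 benzyl (1S,3R,4R,5R)-3-(benzyloxy)-4-{[4-(benzyloxy)-4-oxobutanoyl]oxy}-1-hydroxy-5-[(triethylsilyl)oxy]cyclohexane-1-carboxylate
Product: 15 benzyl (1R,3R,4S,5R)-3-(benzyloxy)-4-{[4-(benzyloxy)-4-oxobutanoyl]oxy}-1,5-dihydroxycyclohexane-1-carboxylate
Conditions: HF·pyridine, pyridine, THF, 0 °C
Reagents that add atoms: none
Why: Fluoride-mediated silyl ether cleavage under buffered, slightly acidic conditions frees O5–H while giving the neighbouring succinate no base-promoted path for acyl migration.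

**Step 10**
Reactants: 15 benzyl (1R,3R,4S,5R)-3-(benzyloxy)-4-{[4-(benzyloxy)-4-oxobutanoyl]oxy}-1,5-dihydroxycyclohexane-1-carboxylate; 8 (2E)-3-[3,4-bis(benzyloxy)phenyl]prop-2-enoyl chloride
Product: 17 benzyl (1S,3R,4R,5R)-3-(benzyloxy)-4-{[4-(benzyloxy)-4-oxobutanoyl]oxy}-1,5-bis({(2E)-3-[3,4-bis(benzyloxy)phenyl]prop-2-enoyl}oxy)cyclohexane-1-carboxylate, via 5-O-monoester 16 (not isolated)
Conditions: 8 (4 equiv), DMAP, pyridine, CH2Cl2, 0 to 40 °C
Reagents that add atoms: none
Why: DMAP-catalysed acylation through the N-acylpyridinium ion should esterify the equatorial secondary O5–H first and then, with excess reagent and warming, the tertiary O1–H of the α-hydroxy ester, with retention at both carbinol carbons.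

**Step 11**
Reactants: 17 benzyl (1S,3R,4R,5R)-3-(benzyloxy)-4-{[4-(benzyloxy)-4-oxobutanoyl]oxy}-1,5-bis({(2E)-3-[3,4-bis(benzyloxy)phenyl]prop-2-enoyl}oxy)cyclohexane-1-carboxylate
Product: 18 (1S,3R,4R,5R)-4-[(3-carboxypropanoyl)oxy]-1,5-bis{[(2E)-3-(3,4-dihydroxyphenyl)prop-2-enoyl]oxy}-3-hydroxycyclohexane-1-carboxylic acid (target)
Conditions: BCl3, pentamethylbenzene, CH2Cl2, −78 to −30 °C; then cold aqueous work-up
Reagents that add atoms: none
Why: Lewis acid-mediated debenzylation with a non-basic cation scavenger should cleave the four aryl benzyl ethers, the secondary benzyl ether and both benzyl esters at low temperature while the cinnamate alkenes and the three alkyl ester linkages, which rule out hydrogenolysis and saponification, stay intact and no stereocentre is touched.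

**Compound list**
1 | 4-(benzyloxy)-4-oxobutanoic acid | OC(=O)CCC(=O)OCc1ccccc1 | starting material
2 | benzyl prop-2-en-1-yl butanedioate | C=CCOC(=O)CCC(=O)OCc1ccccc1 | intermediate
3 | benzyl (1,2,4-trioxolan-3-yl)methyl butanedioate (ozonide) | O=C(CCC(=O)OCc1ccccc1)OCC1OCOO1 | intermediate
4 | benzyl 2-oxoethyl butanedioate | O=CCOC(=O)CCC(=O)OCc1ccccc1 | intermediate
5 | benzyl (Z)-2-[(triethylsilyl)oxy]ethenyl butanedioate | CC[Si](CC)(CC)O/C=C\OC(=O)CCC(=O)OCc1ccccc1 | intermediate
6 | 3,4-bis(benzyloxy)benzaldehyde | O=Cc1ccc(OCc2ccccc2)c(OCc2ccccc2)c1 | starting material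
7 | (2E)-3-[3,4-bis(benzyloxy)phenyl]prop-2-enoic acid | OC(=O)/C=C/c1ccc(OCc2ccccc2)c(OCc2ccccc2)c1 | intermediate
8 | (2E)-3-[3,4-bis(benzyloxy)phenyl]prop-2-enoyl chloride | ClC(=O)/C=C/c1ccc(OCc2ccccc2)c(OCc2ccccc2)c1 | intermediate
9 | 3-(benzyloxy)cyclobutan-1-one | O=C1CC(OCc2ccccc2)C1 | starting material
10 | benzyl{3-[(triethylsilyl)oxy]but-3-en-1-ylidene}oxonium ion (ion pair with the catalyst anion) | C=C(O[Si](CC)(CC)CC)CC=[O+]Cc1ccccc1 | intermediate
11 | 2-[3-(benzyloxy)-3-oxopropyl]-4-{(1R)-1-(benzyloxy)-3-[(triethylsilyl)oxy]but-3-en-1-yl}-5-[(triethylsilyl)oxy]-1,3-dioxolan-2-ylium ion (4,5-trans) | C=C(O[Si](CC)(CC)CC)C[C@@H](OCc1ccccc1)[C@H]1OC(CCC(=O)OCc2ccccc2)=[O+][C@@H]1O[Si](CC)(CC)CC | intermediate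
12 | benzyl (1R,2R,6R)-2-(benzyloxy)-4-oxo-6-[(triethylsilyl)oxy]cyclohexyl butanedioate | O=C(OCc1ccccc1)CCC(=O)O[C@@H]1[C@H](OCc2ccccc2)CC(=O)C[C@H]1O[Si](CC)(CC)CC | intermediate
13 | benzyl (1R,2R,4S,6R)-2-(benzyloxy)-4-hydroxy-4-[tris(methylsulfanyl)methyl]-6-[(triethylsilyl)oxy]cyclohexyl butanedioate | O=C(OCc1ccccc1)CCC(=O)O[C@@H]1[C@H](OCc2ccccc2)C[C@@](O)(C(SC)(SC)SC)C[C@H]1O[Si](CC)(CC)CC | intermediate
14 | benzyl (1S,3R,4R,5R)-3-(benzyloxy)-4-{[4-(benzyloxy)-4-oxobutanoyl]oxy}-1-hydroxy-5-[(triethylsilyl)oxy]cyclohexane-1-carboxylate | O=C(OCc1ccccc1)CCC(=O)O[C@@H]1[C@H](OCc2ccccc2)C[C@@](O)(C(=O)OCc2ccccc2)C[C@H]1O[Si](CC)(CC)CC | intermediate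
15 | benzyl (1R,3R,4S,5R)-3-(benzyloxy)-4-{[4-(benzyloxy)-4-oxobutanoyl]oxy}-1,5-dihydroxycyclohexane-1-carboxylate | O=C(OCc1ccccc1)CCC(=O)O[C@@H]1[C@H](OCc2ccccc2)C[C@@](O)(C(=O)OCc2ccccc2)C[C@H]1O | intermediate
16 | benzyl (1S,3R,4R,5R)-3-(benzyloxy)-4-{[4-(benzyloxy)-4-oxobutanoyl]oxy}-5-({(2E)-3-[3,4-bis(benzyloxy)phenyl]prop-2-enoyl}oxy)-1-hydroxycyclohexane-1-carboxylate | O=C(OCc1ccccc1)CCC(=O)O[C@@H]1[C@H](OCc2ccccc2)C[C@@](O)(C(=O)OCc2ccccc2)C[C@H]1OC(=O)/C=C/c1ccc(OCc2ccccc2)c(OCc2ccccc2)c1 | intermediate
17 | benzyl (1S,3R,4R,5R)-3-(benzyloxy)-4-{[4-(benzyloxy)-4-oxobutanoyl]oxy}-1,5-bis({(2E)-3-[3,4-bis(benzyloxy)phenyl]prop-2-enoyl}oxy)cyclohexane-1-carboxylate | O=C(OCc1ccccc1)CCC(=O)O[C@@H]1[C@H](OCc2ccccc2)C[C@@](OC(=O)/C=C/c2ccc(OCc3ccccc3)c(OCc3ccccc3)c2)(C(=O)OCc2ccccc2)C[C@H]1OC(=O)/C=C/c1ccc(OCc2ccccc2)c(OCc2ccccc2)c1 | intermediate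
18 | (1S,3R,4R,5R)-4-[(3-carboxypropanoyl)oxy]-1,5-bis{[(2E)-3-(3,4-dihydroxyphenyl)prop-2-enoyl]oxy}-3-hydroxycyclohexane-1-carboxylic acid | O=C(O)CCC(=O)O[C@@H]1[C@H](O)C[C@@](OC(=O)/C=C/c2ccc(O)c(O)c2)(C(=O)O)C[C@H]1OC(=O)/C=C/c1ccc(O)c(O)c1 | target

**Step count**
Total: 11 steps. Longest linear sequence: 9 steps (steps 1, 2, 3, 6, 7, 8, 9, 10, 11).

**Steps most likely to fail**

Step 6 (key step, proposed new method). What may go wrong: the silylium catalyst may fail to open the cyclobutanone, the first C–C bond may form with the wrong relative topicity (3,4-trans instead of 3,4-cis) or with low enantiocontrol, and the β-oxygen groups of the product may be lost by elimination. Fallback with known chemistry: starting again from 9 and 5, the cycloaddition is run under the established achiral conditions for 3-alkoxycyclobutanones and silyl enol ethers (EtAlCl2, CH2Cl2, −78 °C, with TiCl4 as the alternative Lewis acid if the 3,4-cis isomer is not favoured). This should give 12 as a racemate together with its enantiomer benzyl (1S,2S,6S)-2-(benzyloxy)-4-oxo-6-[(triethylsilyl)oxy]cyclohexyl butanedioate F1. Diastereomers are removed on silica and the enantiomers are separated by preparative chromatography on a chiral stationary phase, which returns to the route at 12.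

Step 10. What may go wrong: acylation of the hindered tertiary O1–H (syn-axial to the 3-benzyloxy group) may stall at monoester 16, and the succinate may migrate from O4 to O5 before O5 is acylated. Fallback: from 15, heating with Meldrum's acid in toluene at 90 °C, a reagent that also acylates tertiary alcohols, should give benzyl (1S,3R,4R,5R)-3-(benzyloxy)-4-{[4-(benzyloxy)-4-oxobutanoyl]oxy}-1,5-bis[(carboxyacetyl)oxy]cyclohexane-1-carboxylate F2. A twofold Knoevenagel–Doebner condensation of F2 with aldehyde 6 (pyridine, piperidine cat., 60 °C) then builds both E-cinnamate units on the ring and returns to the route at 17.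

Step 11. What may go wrong: incomplete cleavage of the secondary benzyl ether or of the benzyl esters, or Lewis acid-induced acyl migration or ester cleavage during the sevenfold debenzylation. Fallback: from 15 by way of F2 (made as described above), hydrogenolysis (H2, Pd/C, EtOAc) at this stage, where no alkene is present, removes the benzyl ether and both benzyl esters and should give (1S,3R,4R,5R)-1,5-bis[(carboxyacetyl)oxy]-4-[(3-carboxypropanoyl)oxy]-3-hydroxycyclohexane-1-carboxylic acid F3. A twofold Knoevenagel–Doebner condensation of F3 with unprotected 3,4-dihydroxybenzaldehyde (pyridine, piperidine cat., 50 °C) then gives 18 directly, with no protecting group left to remove.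

**Further compounds**
F1 | step 6 | benzyl (1S,2S,6S)-2-(benzyloxy)-4-oxo-6-[(triethylsilyl)oxy]cyclohexyl butanedioate (enantiomer of 12) | O=C(OCc1ccccc1)CCC(=O)O[C@H]1[C@@H](OCc2ccccc2)CC(=O)C[C@@H]1O[Si](CC)(CC)CC
F2 | step 10 | benzyl (1S,3R,4R,5R)-3-(benzyloxy)-4-{[4-(benzyloxy)-4-oxobutanoyl]oxy}-1,5-bis[(carboxyacetyl)oxy]cyclohexane-1-carboxylate | O=C(OCc1ccccc1)CCC(=O)O[C@@H]1[C@H](OCc2ccccc2)C[C@@](OC(=O)CC(=O)O)(C(=O)OCc2ccccc2)C[C@H]1OC(=O)CC(=O)O
F3 | step 11 | (1S,3R,4R,5R)-1,5-bis[(carboxyacetyl)oxy]-4-[(3-carboxypropanoyl)oxy]-3-hydroxycyclohexane-1-carboxylic acid | O=C(O)CCC(=O)O[C@@H]1[C@H](O)C[C@@](OC(=O)CC(=O)O)(C(=O)O)C[C@H]1OC(=O)CC(=O)O
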